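How slowly Je passes on to Jf, set against how fast Ja feeds it, was the first business of the meeting on Tuesday's and Thursday's flasks.

in all of them: Ja 0.23 M; Jb 10 mol%

| flask | Jc | Jd | remark | time |
|---|---|---|---|---|
| beta | 1.2 equiv | 0.62 mol% | run made earlier |  |
| gamma | 1.2 equiv | 0.72 mol% | run made earlier |  |
| Tuesday's | 1.20 equiv | 0.5 mol% |  | 8.0 min |
| Thursday's | 1.20 equiv | 1 mol% |  | 8.0 min |

| run | time / min | Ja / % | Jf / % | Je / % |
|---|---|---|---|---|
| beta | 0.417 | 92.8 | 0 | 6.7 |
| beta | 1.00 | 84.8 | 0.9 | 13.6 |
| beta | 2.50 | 65.3 | 7.3 | 27.3 |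
| beta | 6.00 | 37.1 | 24.8 | 37.6 |
| gamma | 0.667 | 90.6 | 0.6 | 8.2 |
| gamma | 2.00 | 71.5 | 4.3 | 22.8 |
| gamma | 4.00 | 52.6 | 16.2 | 32.3 |
| gamma | 6.00 | 37.9 | 27.7 | 35.7 |

(standard deviation of a reading: 0.5 percentage points)

* which of these there is most of at the end, counted by the Ja in it, Tuesday's (Ja / Je / Jf)
* which of these there is most of at the end, counted by the Ja in it, Thursday's (Ja / Je / Jf)
* final amount of the leader among these, as a percentage of the Ja charged, in Tuesday's
* final amount of the leader among these, as a percentage of the Ja charged, in Thursday's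

- steps thought possible: Jc + Jd + Je -> Jd + Jf; Ja + Jb -> Jb + Je

The first speaker reported that Ja falls at the same pace at both Jd loadings, since 37.1% remains in the beta run and 37.9% in the gamma run at 6.00 min. From the beta run she took a loss constant k_a of 0.165 min⁻¹.

I then argued that Jf's gain should be held against the Je standing, through a hand-over constant h. In the beta run, Jf gains 18 percentage points from 2.50 min to 6.00 min on a mean Je of 32.5%, so h comes to 0.154 min⁻¹. This h, the hand-over constant, is the Jf gained per minute per unit of Je standing, a pseudo-first-order constant. With Ja, Jb and Jc charges held, I scaled it with the Jd loading. That predicts 0.179 min⁻¹ for the gamma run, which reads 0.190 min⁻¹.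

So I put h at 0.124 min⁻¹ on Tuesday's flask, lower than k_a, and at 0.249 min⁻¹ on Thursday's flask, higher than k_a. With Je, as a fraction of the Ja charged at time t, = k_a/(h − k_a)·(e^(−k_a t) − e^(−h t)) and Jf taken as the remainder, I reckoned Tuesday's flask at Je 41.7% and Jf 31.6%. I reckoned Thursday's flask at Je 25.7% and Jf 47.6%. I warned that the step consumes Jc, while h is taken as constant.

The forecaster held instead that “the step looks saturated in Je and first order in Jd”. The forecast gave Je leading at 45% on Tuesday's flask and Jf at 54% on Thursday's. We named the same leaders, but my Thursday's figure is lower.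

    Jc + Jd + Je → Jd + Jf (k = 7.40 M⁻² s⁻¹)
    Ja + Jb → Jb + Je (k = 0.120 M⁻¹ s⁻¹)

Tuesday's flask ends with Je leading at 42.6%, and Thursday's with Jf at 44.2%, which puts the forecast for Thursday's flask 9.8 points high. From 4.00 min to 8.00 min, Thursday's flask reads h = 0.211 min⁻¹, lower than the carried 0.249 min⁻¹, with Jc down to 63.2% of its charge. For the neighbour of Thursday's flask charged with 4 mol% of Jb, k_a scales to 0.0661 min⁻¹, and the reckoning gives Ja 58.9%, Je 16.4% and Jf 24.7%. At 8.00 min that neighbour holds Ja 58.9%, Je 16.6% and Jf 24.5%.

The numbers in the tables stem from a simulated flask on assumed constants.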